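## Retrosynthetic overview

1. Target 32 ⇐ protected lactone 30 (desilylation, then hydrogenolysis) ⇐ succinate 28. The lactone is closed last, after an oxidative 8–8′ coupling of the two enolates of ester 14 and imide 25 (the two-fragment counterpart of the coupling that makes lignans).
2. Imide 25 ⇐ diol 17. The dihydrobenzofuran is closed through the p-quinone methide of an 8–5-type diol (the intermediate of 8–5 phenol coupling, generated here ionically), trans from the preset C3.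
3. 14 and 17 ⇐ one imide 9 + O-benzylvanillin 10. The same (S)-auxiliary gives the anti-aldol (open arm) with Mg and the syn-aldol (closed arm) with boron.
4. Imide 9 ⇐ ethyl dihydroferulate 1 by O-allylation, Claisen rearrangement (puts the carbon at C5) and oxidative cleavage to the arylacetic acid.
5. Ring order: dihydrobenzofuran (step 11), then lactone (step 16).

Assumption: in the Mg aldol (step 6) and the oxidative coupling (step 15) the metal-chelated (Z)-enolate of the (S)-benzyloxazolidinone reacts on the face away from the benzyl group, as in Evans alkylations.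

Locants used: lactone C3/C4, dihydrobenzofuran C2/C3, diol arm C1/C2. Target = lactone (3R,4R), dihydrobenzofuran (2S,3R), diol arm (1S,2S).

## Route

Step 1
Reactants: 1 ethyl 3-(4-hydroxy-3-methoxyphenyl)propanoate
Product: 2 O-allyl ether of 1
Conditions: allyl bromide, K2CO3, acetone, reflux
Reagents that add atoms: allyl bromide, C=CCBr
Why: Williamson ether synthesis (SN2 of the phenoxide on allyl bromide); no stereocentre is involved.

Step 2
Reactants: 2 O-allyl ether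
Product: 3 5-allyl phenol
Conditions: PhNEt2, 200 °C
Reagents that add atoms: none
Why: Aromatic Claisen rearrangement ([3,3]); C5 is the only free ortho position and the para position is blocked, so a single regioisomer forms.

Step 3
Reactants: 3 5-allyl phenol
Product: 4 5-allyl benzyl ether
Conditions: BnBr, K2CO3, DMF, 60 °C
Reagents that add atoms: benzyl bromide, BrCc1ccccc1
Why: Williamson benzylation of the phenol, which must be masked so that it cannot lactonise onto the imide made in step 5.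

Step 4
Reactants: 4 5-allyl benzyl ether
Product: 6 arylacetic acid, via arylacetaldehyde 5 (not isolated)
Conditions: OsO4 (1 mol %), Oxone (4 equiv), DMF, rt
Reagents that add atoms: Oxone (potassium peroxymonosulfate), [K+].[O-]S(=O)(=O)OO; osmium tetroxide (catalytic oxygen carrier), O=[Os](=O)(=O)=O
Why: Borhan-type oxidative alkene cleavage (osmylation, glycol cleavage to the aldehyde, peroxymonosulfate oxidation to the acid) removes the terminal carbon; ester and benzyl ether are inert.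

Step 5
Reactants: 6 arylacetic acid; 7 (4S)-4-benzyl-1,3-oxazolidin-2-one
Product: 9 arylacetyl imide, via mixed pivalic anhydride 8 (not isolated)
Conditions: PivCl, Et3N, THF, −20 °C; then LiCl, 7, rt
Reagents that add atoms: none
Why: Mixed-anhydride N-acylation of the Evans auxiliary; the bulky pivaloyl carbonyl directs attack to the arylacetyl carbonyl.

Step 6
Reactants: 9 arylacetyl imide; 10 4-(benzyloxy)-3-methoxybenzaldehyde
Product: 12 anti-aldol imide, via trimethylsilyl ether 11 (not isolated)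
Conditions: MgCl2 (20 mol %), Et3N, TMSCl, EtOAc, rt; then 1 M HCl/THF, 0 °C
Reagents that add atoms: none
Why: Evans MgCl2-catalysed direct anti-aldol: the chelated (Z)-magnesium enolate adds to the non-enolisable aldehyde on the face away from the auxiliary benzyl group through a boat transition state, and silyl trapping turns the catalyst over; this sets both arm centres (1S,2S after reduction).

Step 7
Reactants: 12 anti-aldol imide
Product: 13 anti-1,3-diol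
Conditions: NaBH4, THF/H2O (4:1), 0 °C to rt
Reagents that add atoms: none
Why: Borohydride reductive cleavage of the N-acyl oxazolidinone (activated acyl) with the ethyl ester untouched; no stereocentre is affected and the auxiliary is recovered.

Step 8
Reactants: 13 anti-1,3-diol
Product: 14 bis-TBS ether (ring-A fragment)
Conditions: TBSOTf, 2,6-lutidine, CH2Cl2, −78 to 0 °C
Reagents that add atoms: tert-butyldimethylsilyl triflate, CC(C)(C)[Si](C)(C)OS(=O)(=O)C(F)(F)F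
Why: Silylation of both hydroxyls so that the ester α-CH2 is the only acidic site in step 15; the groups leave later with buffered fluoride, with no acid.

Step 9
Reactants: 9 arylacetyl imide; 10 4-(benzyloxy)-3-methoxybenzaldehyde
Product: 16 syn-aldol imide, via boron enolate 15 (not isolated)
Conditions: Bu2BOTf, i-Pr2NEt, CH2Cl2, 0 °C; 10, −78 to 0 °C; then pH 7 buffer, MeOH, 30% H2O2, 0 °C
Reagents that add atoms: none
Why: Evans boron syn-aldol through a Zimmerman–Traxler chair with the (Z)-enolate in the dipole-opposed conformation, which sets the arm carbon that becomes dihydrobenzofuran C3 (R after reduction) with the opposite sense to step 6 from the same auxiliary.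

Step 10
Reactants: 16 syn-aldol imide
Product: 17 syn-1,3-diol
Conditions: NaBH4, THF/H2O (4:1), 0 °C to rt
Reagents that add atoms: none
Why: Borohydride reductive cleavage of the N-acyl oxazolidinone as in step 7; the ester survives and no stereocentre is touched.

Step 11
Reactants: 17 syn-1,3-diol
Product: 20 trans-dihydrobenzofuran, via tetraol 18 (not isolated), via quinone methide 19 (not isolated)
Conditions: H2 (1 atm), 10% Pd/C, EtOAc/EtOH, rt; filter; then TsOH·H2O (5 mol %), CH2Cl2, rt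
Reagents that add atoms: none
Why: Hydrogenolysis frees both phenols, then acid ionises the 4-hydroxybenzylic alcohol to p-quinone methide 19 (the intermediate of 8–5 phenol coupling), which the ortho-phenol closes by 5-exo-trig oxa-Michael addition; the fixed C3 places the aryl group trans, giving (2S,3R).

Step 12
Reactants: 20 trans-dihydrobenzofuran
Product: 22 protected dihydrobenzofuran, via benzyl ether 21 (not isolated)
Conditions: BnBr, K2CO3, DMF, rt; then TBSCl, imidazole, rt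
Reagents that add atoms: benzyl bromide, BrCc1ccccc1; tert-butyldimethylsilyl chloride, CC(C)(C)[Si](C)(C)Cl
Why: One-pot Williamson benzylation of the phenol (carbonate does not deprotonate the alcohol) followed by silylation of the primary alcohol; no strong base touches the ester.

Step 13
Reactants: 22 protected dihydrobenzofuran
Product: 23 propanoic acid
Conditions: LiOH, THF/MeOH/H2O, rt; then 1 M HCl to pH 4, 0 °C
Reagents that add atoms: lithium hydroxide, [Li+].[OH-]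
Why: Saponification of the ethyl ester; the primary TBS ether, benzyl ether and dihydrobenzofuran tolerate aqueous LiOH at room temperature.

Step 14
Reactants: 23 propanoic acid; 7 (4S)-4-benzyl-1,3-oxazolidin-2-one
Product: 25 propanoyl imide (ring-B fragment), via mixed pivalic anhydride 24 (not isolated)
Conditions: PivCl, Et3N, THF, −20 °C; then LiCl, 7, rt
Reagents that add atoms: none
Why: Mixed-anhydride N-acylation as in step 5, installing the auxiliary that controls lactone C4.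

Step 15
Reactants: 14 bis-TBS ether (ring-A fragment); 25 propanoyl imide (ring-B fragment)
Product: 28 succinate, via lithium ester enolate 26 (not isolated), via lithium imide enolate 27 (not isolated)
Conditions: LDA (2.2 equiv), THF, −78 °C; then Fe(acac)3 (2.2 equiv), −78 °C to rt
Reagents that add atoms: none
Why: Baran-type Fe(III)-mediated oxidative heterocoupling of an imide enolate with an ester enolate forms the 8–8′ bond; the chelated (Z)-enolate 27 bonds on the face away from the benzyl group, setting the future lactone C4 as R, while the ester α-centre forms as a mixture that step 16 corrects.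

Step 16
Reactants: 28 succinate
Product: 30 protected trans-lactone, via hydroxy ester 29 (not isolated)
Conditions: LiBH4, Et2O/H2O (1 equiv), 0 °C; then DBU, PhMe, 60 °C
Reagents that add atoms: none
Why: Chemoselective hydride reduction of the imide carbonyl over the hindered ester, 5-exo-trig lactonisation with loss of ethanol, and DBU epimerisation α to the lactone carbonyl to the thermodynamically preferred trans-3,4-dibenzyl lactone (3R,4R).

Step 17
Reactants: 30 protected trans-lactone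
Product: 31 tri-O-benzyl triol
Conditions: HF·pyridine, pyridine, THF, 0 °C to rt
Reagents that add atoms: none
Why: Buffered fluoride desilylation of the three TBS ethers; ring A is still O-benzylated, so the freed benzylic alcohol cannot cyclise.

Step 18
Reactants: 31 tri-O-benzyl triol
Product: 32 CNP0186558.2
Conditions: H2 (1 atm), 10% Pd/C, EtOAc/MeOH, rt, stopped after 3 equiv H2; neutral work-up
Reagents that add atoms: none
Why: Hydrogenolysis of the three aryl benzyl ethers under neutral conditions, which spares the benzylic alcohol, the dihydrobenzofuran C–O bond and the lactone and avoids the acid that would close the open arm.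

## Compound list

Abbreviations used in names 26–31:
- ArA = 4-(benzyloxy)-3-[(1S,2S)-1-[4-(benzyloxy)-3-methoxyphenyl]-1,3-bis(tert-butyldimethylsilyloxy)propan-2-yl]-5-methoxyphenyl
- ArB = (2S,3R)-2-[4-(benzyloxy)-3-methoxyphenyl]-3-[(tert-butyldimethylsilyloxy)methyl]-7-methoxy-2,3-dihydro-1-benzofuran-5-yl

1 | ethyl 3-(4-hydroxy-3-methoxyphenyl)propanoate (ethyl dihydroferulate) | CCOC(=O)CCc1ccc(O)c(OC)c1 | starting material
2 | ethyl 3-[3-methoxy-4-(prop-2-en-1-yloxy)phenyl]propanoate | CCOC(=O)CCc1ccc(OCC=C)c(OC)c1 | intermediate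
3 | ethyl 3-[4-hydroxy-3-methoxy-5-(prop-2-en-1-yl)phenyl]propanoate | CCOC(=O)CCc1cc(CC=C)c(O)c(OC)c1 | intermediate
4 | ethyl 3-[4-(benzyloxy)-3-methoxy-5-(prop-2-en-1-yl)phenyl]propanoate | CCOC(=O)CCc1cc(CC=C)c(OCc2ccccc2)c(OC)c1 | intermediate
5 | ethyl 3-[4-(benzyloxy)-3-methoxy-5-(2-oxoethyl)phenyl]propanoate | CCOC(=O)CCc1cc(CC=O)c(OCc2ccccc2)c(OC)c1 | intermediate
6 | [2-(benzyloxy)-5-(3-ethoxy-3-oxopropyl)-3-methoxyphenyl]acetic acid | CCOC(=O)CCc1cc(CC(=O)O)c(OCc2ccccc2)c(OC)c1 | intermediate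
7 | (4S)-4-benzyl-1,3-oxazolidin-2-one | O=C1N[C@@H](Cc2ccccc2)CO1 | starting material
8 | mixed anhydride of acid 6 with pivalic acid | CCOC(=O)CCc1cc(CC(=O)OC(=O)C(C)(C)C)c(OCc2ccccc2)c(OC)c1 | intermediate
9 | ethyl 3-[4-(benzyloxy)-3-{2-[(4S)-4-benzyl-2-oxo-1,3-oxazolidin-3-yl]-2-oxoethyl}-5-methoxyphenyl]propanoate | CCOC(=O)CCc1cc(CC(=O)N2[C@@H](Cc3ccccc3)COC2=O)c(OCc2ccccc2)c(OC)c1 | intermediate
10 | 4-(benzyloxy)-3-methoxybenzaldehyde (O-benzylvanillin) | COc1cc(C=O)ccc1OCc1ccccc1 | starting material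
11 | O-trimethylsilyl ether of 12 (same configuration) | COc1cc([C@@H](O[Si](C)(C)C)[C@H](C(=O)N2[C@@H](Cc3ccccc3)COC2=O)c2cc(CCC(=O)OCC)cc(OC)c2OCc2ccccc2)ccc1OCc1ccccc1 | intermediate
12 | ethyl 3-[4-(benzyloxy)-3-{(1R,2S)-2-[4-(benzyloxy)-3-methoxyphenyl]-1-{[(4S)-4-benzyl-2-oxo-1,3-oxazolidin-3-yl]carbonyl}-2-hydroxyethyl}-5-methoxyphenyl]propanoate (anti-aldol) | COc1cc([C@@H](O)[C@H](C(=O)N2[C@@H](Cc3ccccc3)COC2=O)c2cc(CCC(=O)OCC)cc(OC)c2OCc2ccccc2)ccc1OCc1ccccc1 | intermediate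
13 | ethyl 3-[4-(benzyloxy)-3-{(1S,2S)-1-[4-(benzyloxy)-3-methoxyphenyl]-1,3-dihydroxypropan-2-yl}-5-methoxyphenyl]propanoate | COc1cc([C@@H](O)[C@H](CO)c2cc(CCC(=O)OCC)cc(OC)c2OCc2ccccc2)ccc1OCc1ccccc1 | intermediate
14 | ethyl 3-[4-(benzyloxy)-3-{(1S,2S)-1-[4-(benzyloxy)-3-methoxyphenyl]-1,3-bis(tert-butyldimethylsilyloxy)propan-2-yl}-5-methoxyphenyl]propanoate | COc1cc([C@@H](O[Si](C)(C)C(C)(C)C)[C@H](CO[Si](C)(C)C(C)(C)C)c2cc(CCC(=O)OCC)cc(OC)c2OCc2ccccc2)ccc1OCc1ccccc1 | intermediate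
15 | (Z)-dibutylboron enolate of imide 9 | CCCCB(CCCC)O/C(=C\c1cc(CCC(=O)OCC)cc(OC)c1OCc1ccccc1)N1[C@@H](Cc2ccccc2)COC1=O | intermediate
16 | ethyl 3-[4-(benzyloxy)-3-{(1S,2S)-2-[4-(benzyloxy)-3-methoxyphenyl]-1-{[(4S)-4-benzyl-2-oxo-1,3-oxazolidin-3-yl]carbonyl}-2-hydroxyethyl}-5-methoxyphenyl]propanoate (syn-aldol) | COc1cc([C@@H](O)[C@@H](C(=O)N2[C@@H](Cc3ccccc3)COC2=O)c2cc(CCC(=O)OCC)cc(OC)c2OCc2ccccc2)ccc1OCc1ccccc1 | intermediate
17 | ethyl 3-[4-(benzyloxy)-3-{(1S,2R)-1-[4-(benzyloxy)-3-methoxyphenyl]-1,3-dihydroxypropan-2-yl}-5-methoxyphenyl]propanoate | COc1cc([C@@H](O)[C@@H](CO)c2cc(CCC(=O)OCC)cc(OC)c2OCc2ccccc2)ccc1OCc1ccccc1 | intermediate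
18 | ethyl 3-[3-{(1S,2R)-1,3-dihydroxy-1-(4-hydroxy-3-methoxyphenyl)propan-2-yl}-4-hydroxy-5-methoxyphenyl]propanoate | COc1cc([C@@H](O)[C@@H](CO)c2cc(CCC(=O)OCC)cc(OC)c2O)ccc1O | intermediate
19 | ethyl 3-{4-hydroxy-3-[(2R)-1-hydroxy-3-(3-methoxy-4-oxocyclohexa-2,5-dien-1-ylidene)propan-2-yl]-5-methoxyphenyl}propanoate (p-quinone methide) | COC1=CC(=C[C@@H](CO)c2cc(CCC(=O)OCC)cc(OC)c2O)C=CC1=O | intermediate
20 | ethyl 3-[(2S,3R)-2-(4-hydroxy-3-methoxyphenyl)-3-(hydroxymethyl)-7-methoxy-2,3-dihydro-1-benzofuran-5-yl]propanoate | CCOC(=O)CCc1cc(OC)c2c(c1)[C@H](CO)[C@@H](c1ccc(O)c(OC)c1)O2 | intermediate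
21 | ethyl 3-[(2S,3R)-2-[4-(benzyloxy)-3-methoxyphenyl]-3-(hydroxymethyl)-7-methoxy-2,3-dihydro-1-benzofuran-5-yl]propanoate | CCOC(=O)CCc1cc(OC)c2c(c1)[C@H](CO)[C@@H](c1ccc(OCc3ccccc3)c(OC)c1)O2 | intermediate
22 | ethyl 3-[(2S,3R)-2-[4-(benzyloxy)-3-methoxyphenyl]-3-[(tert-butyldimethylsilyloxy)methyl]-7-methoxy-2,3-dihydro-1-benzofuran-5-yl]propanoate | CCOC(=O)CCc1cc(OC)c2c(c1)[C@H](CO[Si](C)(C)C(C)(C)C)[C@@H](c1ccc(OCc3ccccc3)c(OC)c1)O2 | intermediate
23 | 3-[(2S,3R)-2-[4-(benzyloxy)-3-methoxyphenyl]-3-[(tert-butyldimethylsilyloxy)methyl]-7-methoxy-2,3-dihydro-1-benzofuran-5-yl]propanoic acid | OC(=O)CCc1cc(OC)c2c(c1)[C@H](CO[Si](C)(C)C(C)(C)C)[C@@H](c1ccc(OCc3ccccc3)c(OC)c1)O2 | intermediate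
24 | mixed anhydride of acid 23 with pivalic acid | CC(C)(C)C(=O)OC(=O)CCc1cc(OC)c2c(c1)[C@H](CO[Si](C)(C)C(C)(C)C)[C@@H](c1ccc(OCc3ccccc3)c(OC)c1)O2 | intermediate
25 | (4S)-4-benzyl-3-{3-[(2S,3R)-2-[4-(benzyloxy)-3-methoxyphenyl]-3-[(tert-butyldimethylsilyloxy)methyl]-7-methoxy-2,3-dihydro-1-benzofuran-5-yl]propanoyl}-1,3-oxazolidin-2-one | O=C1OC[C@H](Cc2ccccc2)N1C(=O)CCc1cc(OC)c2c(c1)[C@H](CO[Si](C)(C)C(C)(C)C)[C@@H](c1ccc(OCc3ccccc3)c(OC)c1)O2 | intermediate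
26 | lithium enolate of ester 14 (ethyl 3-ArA-propanoate enolate) | [Li+].COc1cc([C@@H](O[Si](C)(C)C(C)(C)C)[C@H](CO[Si](C)(C)C(C)(C)C)c2cc(CC=C([O-])OCC)cc(OC)c2OCc2ccccc2)ccc1OCc1ccccc1 | intermediate
27 | lithium (Z)-enolate of imide 25 | [Li+].[O-]/C(=C\Cc1cc(OC)c2c(c1)[C@H](CO[Si](C)(C)C(C)(C)C)[C@@H](c1ccc(OCc3ccccc3)c(OC)c1)O2)N1[C@@H](Cc2ccccc2)COC1=O | intermediate
28 | ethyl (2R,3R)-4-[(4S)-4-benzyl-2-oxo-1,3-oxazolidin-3-yl]-2-(ArA-methyl)-3-(ArB-methyl)-4-oxobutanoate (major isomer; its 2S epimer is carried along) | COc1cc([C@@H](O[Si](C)(C)C(C)(C)C)[C@H](CO[Si](C)(C)C(C)(C)C)c2cc(C[C@@H](C(=O)OCC)[C@H](C(=O)N3[C@@H](Cc4ccccc4)COC3=O)Cc3cc(OC)c4c(c3)[C@H](CO[Si](C)(C)C(C)(C)C)[C@@H](c3ccc(OCc5ccccc5)c(OC)c3)O4)cc(OC)c2OCc2ccccc2)ccc1OCc1ccccc1 | intermediate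
29 | ethyl (2R,3R)-2-(ArA-methyl)-3-(ArB-methyl)-4-hydroxybutanoate | COc1cc([C@@H](O[Si](C)(C)C(C)(C)C)[C@H](CO[Si](C)(C)C(C)(C)C)c2cc(C[C@@H](C(=O)OCC)[C@H](CO)Cc3cc(OC)c4c(c3)[C@H](CO[Si](C)(C)C(C)(C)C)[C@@H](c3ccc(OCc5ccccc5)c(OC)c3)O4)cc(OC)c2OCc2ccccc2)ccc1OCc1ccccc1 | intermediate
30 | (3R,4R)-3-(ArA-methyl)-4-(ArB-methyl)oxolan-2-one | COc1cc([C@@H](O[Si](C)(C)C(C)(C)C)[C@H](CO[Si](C)(C)C(C)(C)C)c2cc(C[C@H]3C(=O)OC[C@@H]3Cc3cc(OC)c4c(c3)[C@H](CO[Si](C)(C)C(C)(C)C)[C@@H](c3ccc(OCc5ccccc5)c(OC)c3)O4)cc(OC)c2OCc2ccccc2)ccc1OCc1ccccc1 | intermediate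
31 | (3R,4R)-3-{[4-(benzyloxy)-3-[(1S,2S)-1-[4-(benzyloxy)-3-methoxyphenyl]-1,3-dihydroxypropan-2-yl]-5-methoxyphenyl]methyl}-4-{[(2S,3R)-2-[4-(benzyloxy)-3-methoxyphenyl]-3-(hydroxymethyl)-7-methoxy-2,3-dihydro-1-benzofuran-5-yl]methyl}oxolan-2-one | COc1cc([C@@H](O)[C@H](CO)c2cc(C[C@H]3C(=O)OC[C@@H]3Cc3cc(OC)c4c(c3)[C@H](CO)[C@@H](c3ccc(OCc5ccccc5)c(OC)c3)O4)cc(OC)c2OCc2ccccc2)ccc1OCc1ccccc1 | intermediate
32 | CNP0186558.2: (3R,4R)-3-{[3-[(1S,2S)-1,3-dihydroxy-1-(4-hydroxy-3-methoxyphenyl)propan-2-yl]-4-hydroxy-5-methoxyphenyl]methyl}-4-{[(2S,3R)-2-(4-hydroxy-3-methoxyphenyl)-3-(hydroxymethyl)-7-methoxy-2,3-dihydro-1-benzofuran-5-yl]methyl}oxolan-2-one | COc1cc([C@@H](O)[C@H](CO)c2cc(C[C@H]3C(=O)OC[C@@H]3Cc3cc(OC)c4c(c3)[C@H](CO)[C@@H](c3ccc(O)c(OC)c3)O4)cc(OC)c2O)ccc1O | target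

## Step count and risks

Total steps: 18. Longest linear sequence: 15 (steps 1–5, 9–14, 15–18); the ring-A branch (steps 6–8) joins at step 15.

Most likely to fail, in this order:

Step 15 (oxidative heterocoupling of two large, fully elaborated enolates; homodimers and low conversion are the danger). The fallback sets out from 4 and 25 and comes back at 31. It forms the 8–8′ bond before the diol arm exists, with the cheap partner in excess. LDA on a 3:1 mixture of 4 and 25 gives the lithium enolate of 4 F1 beside enolate 27, and Fe(acac)3 couples them to the allyl-bearing succinate F2. LiBH4 reduces the imide to the hydroxy ester F3 and DBU closes and epimerises it to the trans-lactone F4. OsO4/Oxone cleaves the allyl group through the arylacetaldehyde F5 to the arylacetic acid F6. PivCl/Et3N gives the mixed pivalic anhydride F7, which acylates 7 to the arylacetyl imide F8. The MgCl2/Et3N/TMSCl aldol with 10 gives the trimethylsilyl ether F9 and, after dilute HCl, the anti-aldol F10. NaBH4 in THF/H2O (lactone spared at 0 °C) gives the diol F11, and HF·pyridine removes its single silyl group to give 31.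

Step 6 (the Mg anti-aldol is untested on an α-aryl imide, whose adduct can re-enolise and lose its C2 configuration). The fallback sets out from 6 (through its anhydride 8) and comes back at 14. It sets the arm C2 by the boron aldol and the carbinol by a reagent-controlled ketone reduction. Anhydride 8 acylates (4R)-4-benzyl-1,3-oxazolidin-2-one to the enantiomeric-auxiliary imide F12. Bu2BOTf/i-Pr2NEt gives its (Z)-boron enolate F13, which adds to 10 to give the syn-aldol F14. NaBH4 gives the (1R,2S)-diol F15 and TBSCl/imidazole silylates the primary alcohol to the mono-TBS ether F16. Dess–Martin periodinane gives the aryl ketone F17. Me-CBS (the enantiomer that delivers 1S) with BH3·SMe2 reduces it to the (1S,2S)-alcohol F18, and TBSOTf/2,6-lutidine then gives 14.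

Step 16 (hydride must attack a hindered imide faster than the ester and the newly formed lactone; endocyclic auxiliary opening is also possible). The fallback sets out from 28 and comes back at 29. LiOH/H2O2 removes the auxiliary hydrolytically to the succinic acid monoester F19. BH3·SMe2 reduces only the free acid, giving hydroxy ester 29, which DBU converts to 30 as in step 16.

## Further compounds

F1 | step 15 | lithium enolate of ester 4 | [Li+].CCOC([O-])=CCc1cc(CC=C)c(OCc2ccccc2)c(OC)c1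
F2 | step 15 | ethyl (2R,3R)-4-[(4S)-4-benzyl-2-oxo-1,3-oxazolidin-3-yl]-2-{[4-(benzyloxy)-3-methoxy-5-(prop-2-en-1-yl)phenyl]methyl}-3-(ArB-methyl)-4-oxobutanoate | CCOC(=O)[C@H](Cc1cc(CC=C)c(OCc2ccccc2)c(OC)c1)[C@@H](Cc1cc(OC)c2c(c1)[C@H](CO[Si](C)(C)C(C)(C)C)[C@@H](c1ccc(OCc3ccccc3)c(OC)c1)O2)C(=O)N1[C@@H](Cc2ccccc2)COC1=O
F3 | step 15 | ethyl (2R,3R)-2-{[4-(benzyloxy)-3-methoxy-5-(prop-2-en-1-yl)phenyl]methyl}-3-(ArB-methyl)-4-hydroxybutanoate | CCOC(=O)[C@H](Cc1cc(CC=C)c(OCc2ccccc2)c(OC)c1)[C@@H](Cc1cc(OC)c2c(c1)[C@H](CO[Si](C)(C)C(C)(C)C)[C@@H](c1ccc(OCc3ccccc3)c(OC)c1)O2)CO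
F4 | step 15 | (3R,4R)-3-{[4-(benzyloxy)-3-methoxy-5-(prop-2-en-1-yl)phenyl]methyl}-4-(ArB-methyl)oxolan-2-one | C=CCc1cc(C[C@H]2C(=O)OC[C@@H]2Cc2cc(OC)c3c(c2)[C@H](CO[Si](C)(C)C(C)(C)C)[C@@H](c2ccc(OCc4ccccc4)c(OC)c2)O3)cc(OC)c1OCc1ccccc1
F5 | step 15 | arylacetaldehyde from F4 (2-oxoethyl in place of the allyl group) | O=CCc1cc(C[C@H]2C(=O)OC[C@@H]2Cc2cc(OC)c3c(c2)[C@H](CO[Si](C)(C)C(C)(C)C)[C@@H](c2ccc(OCc4ccccc4)c(OC)c2)O3)cc(OC)c1OCc1ccccc1
F6 | step 15 | arylacetic acid from F4 (carboxymethyl in place of the allyl group) | OC(=O)Cc1cc(C[C@H]2C(=O)OC[C@@H]2Cc2cc(OC)c3c(c2)[C@H](CO[Si](C)(C)C(C)(C)C)[C@@H](c2ccc(OCc4ccccc4)c(OC)c2)O3)cc(OC)c1OCc1ccccc1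
F7 | step 15 | mixed anhydride of acid F6 with pivalic acid | CC(C)(C)C(=O)OC(=O)Cc1cc(C[C@H]2C(=O)OC[C@@H]2Cc2cc(OC)c3c(c2)[C@H](CO[Si](C)(C)C(C)(C)C)[C@@H](c2ccc(OCc4ccccc4)c(OC)c2)O3)cc(OC)c1OCc1ccccc1
F8 | step 15 | (4S)-4-benzyl-1,3-oxazolidin-2-one imide of acid F6 | O=C1OC[C@H](Cc2ccccc2)N1C(=O)Cc1cc(C[C@H]2C(=O)OC[C@@H]2Cc2cc(OC)c3c(c2)[C@H](CO[Si](C)(C)C(C)(C)C)[C@@H](c2ccc(OCc4ccccc4)c(OC)c2)O3)cc(OC)c1OCc1ccccc1
F9 | step 15 | O-trimethylsilyl ether of F10 | COc1cc([C@@H](O[Si](C)(C)C)[C@H](C(=O)N2[C@@H](Cc3ccccc3)COC2=O)c2cc(C[C@H]3C(=O)OC[C@@H]3Cc3cc(OC)c4c(c3)[C@H](CO[Si](C)(C)C(C)(C)C)[C@@H](c3ccc(OCc5ccccc5)c(OC)c3)O4)cc(OC)c2OCc2ccccc2)ccc1OCc1ccccc1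
F10 | step 15 | anti-aldol imide on the lactone core (arm centres as in 12; lactone 3R,4R) | COc1cc([C@@H](O)[C@H](C(=O)N2[C@@H](Cc3ccccc3)COC2=O)c2cc(C[C@H]3C(=O)OC[C@@H]3Cc3cc(OC)c4c(c3)[C@H](CO[Si](C)(C)C(C)(C)C)[C@@H](c3ccc(OCc5ccccc5)c(OC)c3)O4)cc(OC)c2OCc2ccccc2)ccc1OCc1ccccc1
F11 | step 15 | 31 carrying a TBS ether on the dihydrobenzofuran CH2OH | COc1cc([C@@H](O)[C@H](CO)c2cc(C[C@H]3C(=O)OC[C@@H]3Cc3cc(OC)c4c(c3)[C@H](CO[Si](C)(C)C(C)(C)C)[C@@H](c3ccc(OCc5ccccc5)c(OC)c3)O4)cc(OC)c2OCc2ccccc2)ccc1OCc1ccccc1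
F12 | step 6 | ethyl 3-[4-(benzyloxy)-3-{2-[(4R)-4-benzyl-2-oxo-1,3-oxazolidin-3-yl]-2-oxoethyl}-5-methoxyphenyl]propanoate | CCOC(=O)CCc1cc(CC(=O)N2[C@H](Cc3ccccc3)COC2=O)c(OCc2ccccc2)c(OC)c1
F13 | step 6 | (Z)-dibutylboron enolate of imide F12 | CCCCB(CCCC)O/C(=C\c1cc(CCC(=O)OCC)cc(OC)c1OCc1ccccc1)N1[C@H](Cc2ccccc2)COC1=O
F14 | step 6 | ethyl 3-[4-(benzyloxy)-3-{(1R,2R)-2-[4-(benzyloxy)-3-methoxyphenyl]-1-{[(4R)-4-benzyl-2-oxo-1,3-oxazolidin-3-yl]carbonyl}-2-hydroxyethyl}-5-methoxyphenyl]propanoate (syn-aldol) | COc1cc([C@H](O)[C@H](C(=O)N2[C@H](Cc3ccccc3)COC2=O)c2cc(CCC(=O)OCC)cc(OC)c2OCc2ccccc2)ccc1OCc1ccccc1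
F15 | step 6 | ethyl 3-[4-(benzyloxy)-3-{(1R,2S)-1-[4-(benzyloxy)-3-methoxyphenyl]-1,3-dihydroxypropan-2-yl}-5-methoxyphenyl]propanoate | COc1cc([C@H](O)[C@H](CO)c2cc(CCC(=O)OCC)cc(OC)c2OCc2ccccc2)ccc1OCc1ccccc1
F16 | step 6 | ethyl 3-[4-(benzyloxy)-3-{(1R,2S)-1-[4-(benzyloxy)-3-methoxyphenyl]-3-(tert-butyldimethylsilyloxy)-1-hydroxypropan-2-yl}-5-methoxyphenyl]propanoate | COc1cc([C@H](O)[C@H](CO[Si](C)(C)C(C)(C)C)c2cc(CCC(=O)OCC)cc(OC)c2OCc2ccccc2)ccc1OCc1ccccc1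
F17 | step 6 | ethyl 3-[4-(benzyloxy)-3-{(2S)-1-[4-(benzyloxy)-3-methoxyphenyl]-3-(tert-butyldimethylsilyloxy)-1-oxopropan-2-yl}-5-methoxyphenyl]propanoate | COc1cc(C(=O)[C@H](CO[Si](C)(C)C(C)(C)C)c2cc(CCC(=O)OCC)cc(OC)c2OCc2ccccc2)ccc1OCc1ccccc1
F18 | step 6 | ethyl 3-[4-(benzyloxy)-3-{(1S,2S)-1-[4-(benzyloxy)-3-methoxyphenyl]-3-(tert-butyldimethylsilyloxy)-1-hydroxypropan-2-yl}-5-methoxyphenyl]propanoate | COc1cc([C@@H](O)[C@H](CO[Si](C)(C)C(C)(C)C)c2cc(CCC(=O)OCC)cc(OC)c2OCc2ccccc2)ccc1OCc1ccccc1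
F19 | step 16 | (2R,3R)-4-ethoxy-3-(ArA-methyl)-2-(ArB-methyl)-4-oxobutanoic acid | COc1cc([C@@H](O[Si](C)(C)C(C)(C)C)[C@H](CO[Si](C)(C)C(C)(C)C)c2cc(C[C@@H](C(=O)OCC)[C@H](C(=O)O)Cc3cc(OC)c4c(c3)[C@H](CO[Si](C)(C)C(C)(C)C)[C@@H](c3ccc(OCc5ccccc5)c(OC)c3)O4)cc(OC)c2OCc2ccccc2)ccc1OCc1ccccc1
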